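## Structural features

The target is a 1-oxaspiro[4.4]nonane in which ring A, a cyclopentenone (C1 carbinol with OH and CO2Me, C2=C3 alkene with two methoxy groups, C4 ketone, C5), and ring B, a 3(2H)-furanone (C5, O1', C2' bearing the 4-hydroxyphenyl group, C3', C4' ketone), share only the spiro carbon C5. C1 and C5 are neighbouring, fully substituted stereocentres, (1R,5S) in ring A numbering and (5S,6R) in spiro numbering, with the C1 hydroxyl and O1' on one face of ring A and CO2Me and C4' on the other. No carbon of ring A carries hydrogen, so there is no C–H position for late correction and every oxidation level must be delivered by the ring-forming chemistry. The weakest bond is C1–C5, an aldol bond (the C1 hydroxyl is β to both the C4 and the C4' ketone): base can open it, and re-closure would scramble both stereocentres. Further fragile sites are C5 as an α-oxygenated 1,3-dicarbonyl carbon (acyl cleavage by nucleophiles), the C2/C3 vinylogous ester (hydrolysis in strong aqueous acid), the free phenol and the aryl-conjugated alkene of ring B (reduction). The real difficulty is therefore two contiguous quaternary stereocentres inside a fully oxygenated five-membered ring, in one absolute configuration. The key step exploits the fact that C1 of ring A is bonded both to the exocyclic ester carbon and to C2: this is the pattern left when the ketal carbon of a 4,4-dimethoxycyclohexa-2,5-dienone leaves the ring, its two β-carbons becoming C1 and C2 and the ketal carbon becoming CO2Me on C1.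

## Logic of the disconnections

15 from 14. Only the phenolic O–benzyl bond is cut. The phenol must be masked because it would be acylated by 12 and would consume base. Benzyl is chosen because it leaves under neutral conditions, which the aldol bond C1–C5 of 15 requires. No skeletal simplification results. The forward step must stop before the ring B alkene is reduced.

14 from 11 and 12 (through 13). The bonds cut are O1'–C2' and C2'–C3'. A 3(2H)-furanone is the cyclodehydration product of an α'-hydroxy 1,3-diketone, and that diketone is the C-acylation product of a methyl ketone. Ring B and the aryl group are thereby reduced to an acetyl group on C5 and a purchasable aroyl chloride. The forward step needs the acetyl CH3 as the only enolisable site and neither tertiary alcohol present as an alkoxide, which is why both are tied into one ketal in 11.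

11 from 10. The two ketal C–O bonds are cut. The ketal protects C1–OH and C5–OH against retro-aldol cleavage and acyl transfer in the acylation, and only a cis diol can form it. The demand on 10 is the cis relation of the two hydroxyl groups.

10 from 9. The C5–O bond is cut. In 9, C5 is the central carbon of an enolised β-diketone and the most nucleophilic carbon present, so the oxygen can come from an electrophilic oxidant and the neighbouring C1 hydroxyl can steer it. The second stereocentre is thus derived from the first. The forward step must deliver oxygen to the hydroxyl face and not to the ester face.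

9 from 8. The O–acyl bond of the auxiliary on the C1 oxygen is cut. Once the C1 epimers are separated the auxiliary has no further use, and the free hydroxyl is needed as the directing group. The cleavage must not open the C1–C5 bond. This is safe because the β-diketone is held as its enolate under the conditions, and an enolate carbon cannot act as the leaving group of a retro-aldol reaction.

8 from 6 (through 7). This is the strategic cut.
- Retrosynthetically the C1–C2 bond of ring A is broken and the ester carbon is re-inserted between C1 and C5. The retron is a 4-oxocyclopent-2-ene-1-carboxylate and it maps onto a para-quinone monoketal.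
- The gain is large: ring A with its whole oxidation pattern, the quaternary C1 and the methyl ester come from a flat six-membered precursor that is three steps from a purchasable acetophenone.
- The demand is twofold: the ketal carbon must migrate toward the acetyl-bearing carbon, and the cyclopropane must open toward C5. The acetyl group and the choice of an acyl group on the C3 oxygen of 6 provide for both.
- The facial course cannot be steered by a remote auxiliary, so C1 is obtained by separating diastereomers.
- The structures of 6 and 8 were checked atom by atom against this mechanism and are consistent; the design of 6 is kept, with three points attended to.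
  - The auxiliary stays an ester, because an acylated oxygen is a poorer donor than methoxy, and that difference directs the shift.
  - 6 is a vinylogous mixed anhydride. The photolysis is therefore run without an alcohol solvent, with water as the only added nucleophile.
  - The α-carbon of the auxiliary can lose its configuration through a ketene. The acylation therefore uses pyridine and no trialkylamine, and a carbonate auxiliary is held in reserve.

6 from 5. The new ketal C–OMe bond is cut and the ring carbonyl is returned to a phenol (oxidative dearomatisation). This takes the dienone back to an arene. The forward step needs solvent attack at the methoxy-bearing para carbon and not at the ortho one.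

5 from 4. The phenol is traced back to the methoxy group ortho to the acetyl group. Demethylation is placed after the acylation because 4 has only one methoxy group that can chelate a Lewis acid together with the ketone. The site of cleavage is then unambiguous, and no statistical mono-acylation of a symmetrical diol is needed. The Lewis acid must leave the auxiliary untouched.

4 from 1 and 2 (through 3). The aryl O–acyl bond is cut, which leads to two purchasable compounds. The forward step must avoid ketene formation from 3.

## Other disconnections considered

Alternative 1: The cut runs through O1'–C2' and C4–C5, taking ring B and the spiro centre back to an ortho-quinol with the arylethynyl group on its carbinol carbon, A1 (methyl (5S)-5-{[4-(benzyloxy)phenyl]ethynyl}-5-hydroxy-2,3-dimethoxy-6-oxocyclohexa-1,3-diene-1-carboxylate).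
- Forward step: Ph3PAuNTf2, a monovalent gold complex, activates the alkyne. The ketone oxygen closes onto the aryl-bearing alkyne carbon, and the oxocarbenium carbon then accepts the ring alkenyl CH carbon from the carbinol carbon in a 1,2-shift. The six-membered ring contracts to the spiro cyclopentadiene A2.
- In its favour: ring B, the spiro centre and the contraction come from one catalytic step. The shift is suprafacial, so the carbinol configuration of A1 would be transferred to C5. On this point it is better than the chosen plan, which reaches its absolute configuration by separating diastereomers and gives up about half of the material. Cycloisomerisation of α-hydroxy ynones with 1,2-shift to 3(2H)-furanones is a known reaction type.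
- Against it here: A2 lacks two oxygens exactly where the target is most demanding. C1 is sp2 and C4 is CH, so the C1 carbinol must still be created next to the spiro centre. This could be done by singlet-oxygen addition across C1/C4 and Kornblum–DeLaMare opening, but nothing obvious chooses between the O1' face and the C4' face. A1 would have to be made as one enantiomer by hydroxylative dearomatisation of a 2-alkynylphenol, and ortho-quinols of this kind tend to dimerise by Diels–Alder reaction.
- Comparison: on structure, it completes ring B and leaves ring A unfinished, whereas the chosen plan completes ring A in the key step and leaves ring B to classical furanone chemistry. On mechanism, both contract a six-membered dienone; the alternative is stereospecific (better), the chosen step installs the C1 oxidation level and the ester at once (better for C1). On step economy the two are about equal on paper.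

Alternative 2: The cut is C5–O1', back to the aryl 1,3-diketone A3 (1-[4-(benzyloxy)phenyl]-3-(2,6-dihydroxy-3,4-dimethoxyphenyl)propane-1,3-dione).
- Forward step: constant-current oxidation at a graphite anode in HFIP with a chiral aryl iodide mediator, which is oxidised at the anode to its trivalent iodine form. The phenol is activated, and the enol oxygen of the diketone attacks the acyl-bearing ipso carbon. Ring B closes as the spiro cyclohexenedione A4.
- In its favour: A3 is two steps from an acetophenone and 12 (O-acylation, Baker–Venkataraman shift), a shorter way to a ring B spiro compound than the chosen route offers (better). No stoichiometric oxidant is needed, and catalytic enantiocontrol would be better than a resolution if it could be achieved.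
- Against it here: A4 still has a six-membered carbocycle. Its CH2 group would have to be oxidised to the tetrone A5, and then the contraction of alternative 3 to A6 would follow, so the C1 problem is only postponed. A3 is a 2'-hydroxydibenzoylmethane, the classical flavone precursor, and six-membered cyclodehydration by the phenol oxygen competes in an acidic, oxidising medium. The attack must occur at an ipso carbon that bears an acyl group between two hydroxyl groups, for which enantioselective spiro-etherification has little analogy.
- Comparison: on structure, it settles ring B and C5 early and leaves ring A unsolved. On mechanism, the C5–O bond comes from oxidation of the arene, whereas the chosen plan oxidises C5 of a finished ring A; its stereocontrol would be by reagent, the chosen plan's is by substrate. On step economy it is two to three steps shorter on paper (better), but it carries two open selectivity questions against one separation and one directed oxidation.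

Alternative 3: The cut is the C1–C5 bond together with the ester, back to the spiro tetrone A5 ((5S)-2-[4-(benzyloxy)phenyl]-8,9-dimethoxy-1-oxaspiro[4.5]deca-2,8-diene-4,6,7,10-tetrone), whose six-membered ring holds a 1,2-dione next to the spiro carbon.
- Forward step: Mg(OMe)2 in MeOH adds methoxide to the dione carbonyl next to the spiro carbon, and the spiro carbon migrates to the neighbouring carbonyl carbon (benzilic ester rearrangement). This forms C1–C5, the methyl ester and the tertiary alkoxide, and gives A6, the O-benzyl ether of the target, which is the same compound as 14.
- In its favour: like the chosen key step it delivers ring A with full oxidation pattern, CO2Me and the C1 carbinol in one operation. Here both rings and the spiro centre are already present, so only debenzylation would remain: one step after the key step against five (clearly better). Attack at either dione carbonyl leads to the same constitution. The route is plausibly biomimetic.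
- Against it here: the C1 configuration would have to be induced by the spiro centre alone (O1' against C4'), with no element that clearly prefers one course. Methoxide has a damaging alternative in acyl cleavage of the bond between C5 and the attacked carbonyl, since a carbon flanked by two ketones is an excellent leaving carbanion. A5 is a hydrate-prone polycarbonyl compound that must itself be made as one enantiomer, for instance through A4.
- Comparison: on structure, the retron (α-hydroxy ester on a contracted ring) is the same as in the chosen plan. On mechanism, it is an anionic 1,2-shift in a base-labile setting against a photochemical shift under acidic conditions; the chosen plan secures C1 by a separation, the alternative by unguided diastereoselection. On step economy the alternative is shorter after the key step, while the chosen plan is shorter and safer before it (three steps to 6).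

Key step: step 4

Remark: 8 and 9 should exist as chelated enols; they are drawn as C5 keto forms, so C5 has no descriptor before step 6. Ring A locants (C1–C5) and ring B locants (O1'–C4') are used for all intermediates. 1, 2 and 12 are taken as catalogue compounds.

## Route

Step 1
Reactants: 1 2'-hydroxy-3',4',5',6'-tetramethoxyacetophenone; 2 (S)-O-methylmandelic acid
Product: 4 2-acetyl-3,4,5,6-tetramethoxyphenyl (S)-2-methoxy-2-phenylacetate, via (S)-2-methoxy-2-phenylacetyl chloride 3 (not isolated)
Conditions: 2, (COCl)2, cat. DMF, CH2Cl2, 0 °C → rt, evaporate; then 1, pyridine, CH2Cl2, −20 → 0 °C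
Reagents that add atoms: none
Why: Nucleophilic acyl substitution; O-acylation of the chelated phenol of a 2'-hydroxyacetophenone by an acid chloride in pyridine is the standard first stage of Baker–Venkataraman sequences on this ring type, and pyridine at low temperature instead of a trialkylamine keeps 3 from forming the ketene that would erase the auxiliary's stereocentre.

Step 2
Reactants: 4 2-acetyl-3,4,5,6-tetramethoxyphenyl (S)-2-methoxy-2-phenylacetate
Product: 5 2-acetyl-3-hydroxy-4,5,6-trimethoxyphenyl (S)-2-methoxy-2-phenylacetate
Conditions: BCl3 (1.3 equiv), CH2Cl2, −78 → 0 °C; aq. NaHCO3
Reagents that add atoms: none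
Why: Chelation-controlled ortho-demethylation: BCl3 bridges the acetyl oxygen and the only methoxy group ortho to it, and chloride removes that methyl; the other three methoxy groups have no carbonyl partner, and the aryl ester and the α-methoxy ester of the auxiliary should survive a small excess at low temperature.

Step 3
Reactants: 5 2-acetyl-3-hydroxy-4,5,6-trimethoxyphenyl (S)-2-methoxy-2-phenylacetate
Product: 6 2-acetyl-4,4,5,6-tetramethoxy-3-[(S)-2-methoxy-2-phenylacetoxy]cyclohexa-2,5-dien-1-one
Conditions: PhI(OAc)2 (1.1 equiv), MeOH, −10 °C, 15 min; cold aq. NaHCO3; used at once
Reagents that add atoms: methanol CO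
Why: Oxidative dearomatisation of a para-methoxyphenol to the para-quinone monoketal: the phenol is activated on iodine and methanol adds at the methoxy-bearing para carbon, the position best able to carry the positive charge; the product is a vinylogous mixed anhydride, hence the short cold contact with methanol.

Step 4
Reactants: 6 2-acetyl-4,4,5,6-tetramethoxy-3-[(S)-2-methoxy-2-phenylacetoxy]cyclohexa-2,5-dien-1-one
Product: 8 methyl (1S)-5-acetyl-2,3-dimethoxy-1-{[(2S)-2-methoxy-2-phenylacetyl]oxy}-4-oxocyclopent-2-ene-1-carboxylate, via cis-fused bicyclo[3.1.0]hexenone 7 (not isolated)
Conditions: hν (350 nm, Pyrex), degassed MeCN/AcOH (9:1), H2O (5 equiv), 0–5 °C, to full conversion; then chromatography or crystallisation to separate the C1 epimers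
Reagents that add atoms: water O
Why: Excitation of the cross-conjugated dienone leads to bonding of its two β-carbons (the acyloxy-bearing carbon, later C1, and the methoxy-bearing carbon, later C2), which closes ring A as the five-membered part of a cyclopropyl oxyallyl zwitterion; this is a transannular 1,3-closure across the ketal carbon, a ring contraction to which no end-to-end cyclisation class applies. The ketal carbon then moves in a 1,4-sigmatropic shift from the methoxy-bearing carbon to the acetyl-bearing carbon (later C5) and gives lumiketone 7. This direction is expected because it leaves the developing positive charge on a carbon with a methoxy donor, whereas the opposite shift would leave it on the carbon whose oxygen is acylated and therefore the poorer donor, which is the reason for attaching the auxiliary as an ester. In 7 the cyclopropanone ketal is a donor–acceptor cyclopropane: its bond to C5 breaks because C5 becomes a β-diketone enolate, and the dimethoxycarbenium ion left on C1 takes up water and loses methanol to give the methyl ester. Acetic acid is present so that 7 opens as it forms and does not absorb a second photon, and methanol is avoided as solvent because it would cleave the enol ester of 6. The closest known reaction type is the lumiketone (type A) photorearrangement of 4,4-disubstituted cyclohexa-2,5-dienones, quinone monoketals included, with solvolytic opening of the cyclopropanone ketal to cyclopentenone esters. C1 is the only new stereocentre that persists (C5 is enolised); its configuration depends on the face over which the ketal carbon travels, which the remote mandelate can bias only weakly, so both C1 epimers are expected in comparable amounts, control comes from separating them as diastereomers, and the (1S) isomer is taken on.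

Step 5
Reactants: 8 methyl (1S)-5-acetyl-2,3-dimethoxy-1-{[(2S)-2-methoxy-2-phenylacetyl]oxy}-4-oxocyclopent-2-ene-1-carboxylate
Product: 9 methyl (1S)-5-acetyl-1-hydroxy-2,3-dimethoxy-4-oxocyclopent-2-ene-1-carboxylate
Conditions: K2CO3 (2 equiv), MeOH, 0 °C → rt; then 1 M HCl to pH 3
Reagents that add atoms: none
Why: Transesterification of an α-alkoxy and therefore activated ester whose alkoxide is a good leaving group; the β-diketone is deprotonated first and as its enolate can neither leave in a retro-aldol cleavage of C1–C5 nor lose the acetyl group, methoxide exchange at the ring ester and the vinylogous ester is degenerate, and loss of the C1 oxygen would require an antiaromatic cyclopentadienone.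

Step 6
Reactants: 9 methyl (1S)-5-acetyl-1-hydroxy-2,3-dimethoxy-4-oxocyclopent-2-ene-1-carboxylate
Product: 10 methyl (1S,5S)-5-acetyl-1,5-dihydroxy-2,3-dimethoxy-4-oxocyclopent-2-ene-1-carboxylate
Conditions: mCPBA (1.1 equiv), CH2Cl2, −20 → 0 °C
Reagents that add atoms: 3-chloroperbenzoic acid (mCPBA) OOC(=O)c1cccc(Cl)c1
Why: Electrophilic hydroxylation of a β-diketone enol by a peracid (epoxidation of the enol double bond and collapse to the α-hydroxy diketone); the C1 hydroxyl is allylic to the enol and hydrogen-bonds the peracid, and the ester on the other face is the larger group, so both effects should send oxygen to the hydroxyl face and set C5 with its OH cis to C1–OH.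

Step 7
Reactants: 10 methyl (1S,5S)-5-acetyl-1,5-dihydroxy-2,3-dimethoxy-4-oxocyclopent-2-ene-1-carboxylate
Product: 11 methyl (3aR,6aS)-6a-acetyl-4,5-dimethoxy-2,2-dimethyl-6-oxo-6,6a-dihydro-3aH-cyclopenta[d][1,3]dioxole-3a-carboxylate
Conditions: 2-methoxypropene (3 equiv), PPTS (10 mol %), CH2Cl2, 0 °C → rt
Reagents that add atoms: 2-methoxypropene COC(C)=C
Why: Acid-catalysed ketal formation (acetonide protection); only a cis 1,2-diol on a five-membered ring can close the cis-fused dioxolane, so the step masks both tertiary alcohols for the acylation and at the same time removes any trans diol from the series.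

Step 8
Reactants: 11 methyl (3aR,6aS)-6a-acetyl-4,5-dimethoxy-2,2-dimethyl-6-oxo-6,6a-dihydro-3aH-cyclopenta[d][1,3]dioxole-3a-carboxylate; 12 4-(benzyloxy)benzoyl chloride
Product: 14 methyl (5S,6R)-2-[4-(benzyloxy)phenyl]-6-hydroxy-7,8-dimethoxy-4,9-dioxo-1-oxaspiro[4.4]nona-2,7-diene-6-carboxylate, via acetonide-protected 1,3-diketone 13 (not isolated)
Conditions: MgBr2·OEt2 (2.5 equiv), iPr2NEt (3 equiv), CH2Cl2, 0 °C → rt; 1 M HCl wash; then TFA/H2O (9:1), 0 °C → rt
Reagents that add atoms: none
Why: Crossed Claisen-type C-acylation by soft enolisation: MgBr2 chelated by the ketone and the neighbouring ketal oxygen makes the acetyl CH3, the only enolisable position, acidic enough for iPr2NEt, and the magnesium enolate is acylated on carbon to the chelated 1,3-diketone 13; in aqueous TFA the C5 oxygen attacks the activated aryl ketone (5-exo-trig), the ketal carbon leaves as acetone and loss of water gives the 3(2H)-furanone (acid cyclodehydration of an α'-hydroxy 1,3-diketone), while C1–OH, trans to the side chain, could compete only through a strained trans-fused six-membered ring; no stereocentre is touched.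

Step 9
Reactants: 14 methyl (5S,6R)-2-[4-(benzyloxy)phenyl]-6-hydroxy-7,8-dimethoxy-4,9-dioxo-1-oxaspiro[4.4]nona-2,7-diene-6-carboxylate
Product: 15 methyl (5S,6R)-6-hydroxy-2-(4-hydroxyphenyl)-7,8-dimethoxy-4,9-dioxo-1-oxaspiro[4.4]nona-2,7-diene-6-carboxylate
Conditions: H2 (1 atm), 10% Pd/C, EtOAc, rt, stopped at full conversion
Reagents that add atoms: none
Why: Hydrogenolysis of an aryl benzyl ether; the neutral medium spares the base-labile C1–C5 aldol bond, and the tetrasubstituted push–pull alkene of ring A and the aryl-conjugated enol ether alkene of ring B should be reduced much more slowly than the benzylic C–O bond is cleaved.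

## Compound list

1 | 2'-hydroxy-3',4',5',6'-tetramethoxyacetophenone | CC(=O)c1c(O)c(OC)c(OC)c(OC)c1OC | starting material
2 | (S)-O-methylmandelic acid ((S)-2-methoxy-2-phenylacetic acid) | CO[C@@H](c1ccccc1)C(=O)O | starting material
3 | (S)-2-methoxy-2-phenylacetyl chloride | CO[C@@H](c1ccccc1)C(Cl)=O | intermediate
4 | 2-acetyl-3,4,5,6-tetramethoxyphenyl (S)-2-methoxy-2-phenylacetate | CC(=O)c1c(OC(=O)[C@@H](OC)c2ccccc2)c(OC)c(OC)c(OC)c1OC | intermediate
5 | 2-acetyl-3-hydroxy-4,5,6-trimethoxyphenyl (S)-2-methoxy-2-phenylacetate | CC(=O)c1c(O)c(OC)c(OC)c(OC)c1OC(=O)[C@@H](OC)c2ccccc2 | intermediate
6 | 2-acetyl-4,4,5,6-tetramethoxy-3-[(S)-2-methoxy-2-phenylacetoxy]cyclohexa-2,5-dien-1-one | CC(=O)C1=C(OC(=O)[C@@H](OC)c2ccccc2)C(OC)(OC)C(OC)=C(OC)C1=O | intermediate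
7 | (1R,5S)-1-acetyl-3,4,6,6-tetramethoxy-2-oxobicyclo[3.1.0]hex-3-en-5-yl (S)-2-methoxy-2-phenylacetate | CC(=O)[C@@]12C(=O)C(OC)=C(OC)[C@]1(OC(=O)[C@@H](OC)c3ccccc3)C2(OC)OC | intermediate
8 | methyl (1S)-5-acetyl-2,3-dimethoxy-1-{[(2S)-2-methoxy-2-phenylacetyl]oxy}-4-oxocyclopent-2-ene-1-carboxylate (C5 enolised) | COC(=O)[C@@]1(OC(=O)[C@@H](OC)c2ccccc2)C(OC)=C(OC)C(=O)C1C(C)=O | intermediate
9 | methyl (1S)-5-acetyl-1-hydroxy-2,3-dimethoxy-4-oxocyclopent-2-ene-1-carboxylate (C5 enolised) | COC(=O)[C@@]1(O)C(OC)=C(OC)C(=O)C1C(C)=O | intermediate
10 | methyl (1S,5S)-5-acetyl-1,5-dihydroxy-2,3-dimethoxy-4-oxocyclopent-2-ene-1-carboxylate (cis diol) | COC(=O)[C@@]1(O)C(OC)=C(OC)C(=O)[C@@]1(O)C(C)=O | intermediate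
11 | methyl (3aR,6aS)-6a-acetyl-4,5-dimethoxy-2,2-dimethyl-6-oxo-6,6a-dihydro-3aH-cyclopenta[d][1,3]dioxole-3a-carboxylate (acetonide of 10) | COC(=O)[C@@]1(OC(C)(C)O2)C(OC)=C(OC)C(=O)[C@@]12C(C)=O | intermediate
12 | 4-(benzyloxy)benzoyl chloride | O=C(Cl)c1ccc(OCc2ccccc2)cc1 | starting material
13 | methyl (3aR,6aS)-6a-{3-[4-(benzyloxy)phenyl]-3-oxopropanoyl}-4,5-dimethoxy-2,2-dimethyl-6-oxo-6,6a-dihydro-3aH-cyclopenta[d][1,3]dioxole-3a-carboxylate | COC(=O)[C@@]1(OC(C)(C)O2)C(OC)=C(OC)C(=O)[C@@]12C(=O)CC(=O)c1ccc(OCc3ccccc3)cc1 | intermediate
14 | methyl (5S,6R)-2-[4-(benzyloxy)phenyl]-6-hydroxy-7,8-dimethoxy-4,9-dioxo-1-oxaspiro[4.4]nona-2,7-diene-6-carboxylate | COC(=O)[C@@]1(O)C(OC)=C(OC)C(=O)[C@]12OC(c1ccc(OCc3ccccc3)cc1)=CC2=O | intermediate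
15 | methyl (5S,6R)-6-hydroxy-2-(4-hydroxyphenyl)-7,8-dimethoxy-4,9-dioxo-1-oxaspiro[4.4]nona-2,7-diene-6-carboxylate | COC(=O)[C@@]1(O)C(OC)=C(OC)C(=O)[C@]12OC(c1ccc(O)cc1)=CC2=O | target

## Step count and least certain steps

Total: 9 steps. Longest linear sequence: 9 steps (1 or 2 to 15); 12 enters as purchased in step 8.

Step 4 (key step). The most likely failure is loss or migration of the acyloxy group before the skeleton has rearranged, by solvolysis of the vinylogous anhydride in the wet acidic medium or by a light-induced acyl shift. Behind it stands migration of the ketal carbon toward the methoxy-bearing α-carbon, which would place the ester on the wrong ring carbon. Both arise because the two halves of the dienone differ only in acetyl/acyloxy against methoxy/methoxy. Separation of the C1 epimers may also be poor, because the auxiliary's stereocentre is three bonds from C1 and the compounds are enolised. The fallback exchanges the ester auxiliary for a carbonate. A carbonate is a weaker acylating agent, has no stereocentre next to its carbonyl group, and still leaves the oxygen a weak donor.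
- It sets out from 1, which is treated with (1R,2S,5R)-menthyl chloroformate and pyridine to give 2-acetyl-3,4,5,6-tetramethoxyphenyl (1R,2S,5R)-menthyl carbonate F1.
- BCl3 as in step 2 gives 2-acetyl-3-hydroxy-4,5,6-trimethoxyphenyl (1R,2S,5R)-menthyl carbonate F2.
- PhI(OAc)2 in methanol gives 2-acetyl-4,4,5,6-tetramethoxy-3-{[(1R,2S,5R)-menthyloxy]carbonyloxy}cyclohexa-2,5-dien-1-one F3.
- Irradiation as in step 4 and separation of the C1 epimers gives methyl (1S)-5-acetyl-2,3-dimethoxy-1-{[(1R,2S,5R)-menthyloxy]carbonyloxy}-4-oxocyclopent-2-ene-1-carboxylate F4.
- K2CO3 in methanol cleaves the carbonate, the C1 alkoxide being the best leaving group, and the fallback comes back to the route at 9.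

Step 2. The most likely failure is attack of BCl3 on the auxiliary alongside the wanted demethylation: cleavage of its benzylic methyl ether, or loss of configuration at its α-carbon through a boron chelate of the ester. The fallback inverts the order so that the Lewis acid never meets the auxiliary. It sets out from 1, which with excess BCl3 (−78 °C → rt) loses the methyl group ortho to the acetyl group and gives 2',6'-dihydroxy-3',4',5'-trimethoxyacetophenone F5. F5 is C2-symmetric, so its two phenols are equivalent. One of them is acylated with 1 equivalent of 3 in pyridine; the second phenol is then the hydrogen-bonded and less reactive one. The fallback comes back to the route at 5. Its cost is that this demethylation has no free chelation site and is slower and less clean than step 2.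

Step 6. The most likely failure is poor facial selectivity, with oxygen delivered to the ester face, because hydrogen-bond guidance is weak for a tertiary, electron-poor alcohol. Overoxidation of the new α-hydroxy diketone by oxygen insertion is a second possibility. The fallback replaces hydrogen-bond guidance by covalent delivery within a metal alkoxide. It sets out from 9, which is treated with tBuOOH and catalytic VO(acac)2 in CH2Cl2. The C1 alkoxide binds vanadium together with the peroxide, and the oxygen is passed to the allylic enol carbon C5 from the face of the C1 oxygen (vanadium-catalysed hydroxyl-directed epoxidation). The fallback comes back to the route at 10 and makes no new compound. In either variant the unwanted trans diol cannot form 11 and is removed in step 7.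

Step 8. The most likely failures are O-acylation of the magnesium enolate or Lewis-acid opening of the ketal instead of C-acylation, and, in the acid stage, hydrolysis of the ring A vinylogous ester before cyclodehydration is complete. The fallback builds the diketone by aldol addition and oxidation instead of acylation. It sets out from 11, whose lithium enolate (LiHMDS, THF, −78 °C) adds to 4-(benzyloxy)benzaldehyde within minutes, before it can attack the cis ester. This gives methyl (3aR,6aS)-6a-{3-[4-(benzyloxy)phenyl]-3-hydroxypropanoyl}-4,5-dimethoxy-2,2-dimethyl-6-oxo-6,6a-dihydro-3aH-cyclopenta[d][1,3]dioxole-3a-carboxylate F6 as a mixture of carbinol epimers, which converge. Dess–Martin periodinane oxidises F6 and the fallback comes back to the route at 13, before the TFA stage.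

Step 9. The most likely failure is over-reduction: saturation of the C2'=C3' alkene of ring B once the benzyl group is gone. The fallback removes the benzyl group without hydrogen. It sets out from 14, which is treated with BCl3 and pentamethylbenzene in CH2Cl2 at −78 °C. The Lewis acid ionises the benzyl ether and the arene traps the benzyl cation. The fallback comes back to the route at 15 and makes no new compound. Low temperature and short contact are needed so that the ring A methoxy groups next to the carbonyl are not demethylated.

## Further compounds

F1 | step 4 | 2-acetyl-3,4,5,6-tetramethoxyphenyl (1R,2S,5R)-menthyl carbonate | CC(=O)c1c(OC(=O)O[C@H]2[C@H](C(C)C)CC[C@@H](C)C2)c(OC)c(OC)c(OC)c1OC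
F2 | step 4 | 2-acetyl-3-hydroxy-4,5,6-trimethoxyphenyl (1R,2S,5R)-menthyl carbonate | CC(=O)c1c(O)c(OC)c(OC)c(OC)c1OC(=O)O[C@H]2[C@H](C(C)C)CC[C@@H](C)C2
F3 | step 4 | 2-acetyl-4,4,5,6-tetramethoxy-3-{[(1R,2S,5R)-menthyloxy]carbonyloxy}cyclohexa-2,5-dien-1-one | CC(=O)C1=C(OC(=O)O[C@H]2[C@H](C(C)C)CC[C@@H](C)C2)C(OC)(OC)C(OC)=C(OC)C1=O
F4 | step 4 | methyl (1S)-5-acetyl-2,3-dimethoxy-1-{[(1R,2S,5R)-menthyloxy]carbonyloxy}-4-oxocyclopent-2-ene-1-carboxylate | COC(=O)[C@@]1(OC(=O)O[C@H]2[C@H](C(C)C)CC[C@@H](C)C2)C(OC)=C(OC)C(=O)C1C(C)=O
F5 | step 2 | 2',6'-dihydroxy-3',4',5'-trimethoxyacetophenone | CC(=O)c1c(O)c(OC)c(OC)c(OC)c1O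
F0 | step 6 | none | none
F6 | step 8 | methyl (3aR,6aS)-6a-{3-[4-(benzyloxy)phenyl]-3-hydroxypropanoyl}-4,5-dimethoxy-2,2-dimethyl-6-oxo-6,6a-dihydro-3aH-cyclopenta[d][1,3]dioxole-3a-carboxylate (carbinol epimers) | COC(=O)[C@@]1(OC(C)(C)O2)C(OC)=C(OC)C(=O)[C@@]12C(=O)CC(O)c1ccc(OCc3ccccc3)cc1
F0 | step 9 | none | none
A1 | alternative 1 | methyl (5S)-5-{[4-(benzyloxy)phenyl]ethynyl}-5-hydroxy-2,3-dimethoxy-6-oxocyclohexa-1,3-diene-1-carboxylate | COC(=O)C1=C(OC)C(OC)=C[C@](O)(C#Cc2ccc(OCc3ccccc3)cc2)C1=O
A2 | alternative 1 | methyl (5S)-2-[4-(benzyloxy)phenyl]-7,8-dimethoxy-4-oxo-1-oxaspiro[4.4]nona-2,6,8-triene-6-carboxylate | COC(=O)C1=C(OC)C(OC)=C[C@]12OC(c1ccc(OCc3ccccc3)cc1)=CC2=O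
A3 | alternative 2 | 1-[4-(benzyloxy)phenyl]-3-(2,6-dihydroxy-3,4-dimethoxyphenyl)propane-1,3-dione | O=C(CC(=O)c1ccc(OCc2ccccc2)cc1)c1c(O)cc(OC)c(OC)c1O
A4 | alternative 2 | (5S)-2-[4-(benzyloxy)phenyl]-8,9-dimethoxy-1-oxaspiro[4.5]deca-2,8-diene-4,6,10-trione | O=C1CC(OC)=C(OC)C(=O)[C@]12OC(c1ccc(OCc3ccccc3)cc1)=CC2=O
A5 | alternative 3 | (5S)-2-[4-(benzyloxy)phenyl]-8,9-dimethoxy-1-oxaspiro[4.5]deca-2,8-diene-4,6,7,10-tetrone | O=C1C(=O)C(OC)=C(OC)C(=O)[C@]12OC(c1ccc(OCc3ccccc3)cc1)=CC2=O
A6 | alternative 3 | methyl (5S,6R)-2-[4-(benzyloxy)phenyl]-6-hydroxy-7,8-dimethoxy-4,9-dioxo-1-oxaspiro[4.4]nona-2,7-diene-6-carboxylate (identical with 14) | COC(=O)[C@@]1(O)C(OC)=C(OC)C(=O)[C@]12OC(c1ccc(OCc3ccccc3)cc1)=CC2=O
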